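The earlier runs and the new flask stem from a simulated flask from invented constants, noise included.

The south-west run holds 73.7% of product, target and isomer counted together, at 50.0 min, from 1.5 equiv of reagent. We ask what the three flasks below make of that same charge.

| setting | south-west | south-east | north-west | north | alpha | eta | gamma |
|---|---|---|---|---|---|---|---|
| starting material | 0.12 M | 0.12 M | 0.12 M | 0.060 M | 0.12 M (fed, over 40 min) | 0.12 M | 0.12 M |
| reagent | 1.5 equiv | 1 equiv | 2.2 equiv | 1.5 equiv | 1.50 equiv | 1.50 equiv | 1.50 equiv (fed, over 40 min) |
| remark | run made earlier | run made earlier | run made earlier | run made earlier | all else is in the flask from the start; the feed brings no volume worth counting | everything together at the start | all else is in the flask from the start; the feed brings no volume worth counting |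
| time |  |  |  |  | 50 min | 50 min | 50 min |

| run | time / min | isomer of the product / % | target / % |
|---|---|---|---|
| south-west | 4.00 | 16.3 | 21.3 |
| south-west | 6.00 | 19.6 | 24.9 |
| south-west | 10.0 | 24.2 | 30.2 |
| south-west | 15.0 | 27.7 | 33.6 |
| south-west | 20.0 | 30.0 | 35.4 |
| south-west | 30.0 | 31.1 | 37.9 |
| south-west | 50.0 | 33.1 | 40.6 |
| south-east | 2.50 | 10.3 | 15.4 |
| south-east | 4.00 | 14.6 | 18.6 |
| south-east | 6.00 | 17.9 | 22.4 |
| south-east | 8.00 | 19.7 | 25.1 |
| south-east | 12.0 | 23.6 | 28.9 |
| south-east | 20.0 | 27.6 | 33.7 |
| south-east | 30.0 | 28.2 | 35.3 |
| north-west | 2.50 | 12.7 | 18.8 |
| north-west | 4.00 | 18.3 | 22.4 |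
| north-west | 6.00 | 21.0 | 27.1 |
| north-west | 8.00 | 24.2 | 29.1 |
| north-west | 12.0 | 27.3 | 33.5 |
| north-west | 20.0 | 29.9 | 37.4 |
| north-west | 30.0 | 33.5 | 40.5 |
| north | 6.00 | 11.0 | 15.0 |
| north | 12.0 | 16.3 | 20.8 |
| north | 20.0 | 21.2 | 25.1 |
| north | 25.0 | 22.4 | 27.0 |
| north | 30.0 | 23.4 | 28.9 |

(standard deviation of a reading: 0.5 percentage points)

- the earlier runs were read with a standard deviation of 0.5 percentage points
- steps thought possible: starting material + reagent -> target; 2 reagent -> homo dimer; target <-> isomer of the product; starting material <-> dormant form

- the flask that comes out highest in amount of isomer of the product, in percent of the starting material charged, or "all alike" when all lie within 1.5 percentage points (alpha / eta / gamma / all alike)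
- isomer of the product at the end, in percent of the starting material charged, alpha
- isomer of the product at the end, in percent of the starting material charged, eta
- isomer of the product at the end, in percent of the starting material charged, gamma

We read the last row of each table. Dividing the rate at which reagent goes by the rate at which product forms removes time and leaves the reagent cost, the reagent spent per product made, a selectivity factor turned over. Taking the charge as the most that can have been spent, the cost is at most 2.04 in the south-west run, 1.57 in the south-east run and 2.97 in the north-west run. So the south-east ceiling is lower than the north-west one. The same row of the south-west run gives isomer as 44.9% of product.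

Our own reckoning follows from this. Gamma holds [reagent] low, so we assume that it spends its whole charge at the south-east ceiling, and that estimate gives 42.8% of isomer. Alpha leaves reagent standing while starting material trickles in, so we assume the north-west ceiling for it, and that estimate gives 22.7% of isomer. Eta repeats the south-west run. These two figures are estimates and not bounds, but set beside the 33.1% of isomer read at 50.0 min in the south-west run they give our order: gamma, eta, alpha.

The forecast names gamma, with 15.5% for alpha, 33.2% for eta and 35.5% for gamma, on the ground that “Gamma keeps reagent low and suppresses dimer”. Its gamma and alpha figures are lower than our estimates.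

The flasks end at 13.5% in alpha, 33.6% in eta and 35.3% in gamma, so gamma stands highest.

    starting material + reagent → target, rate k1*[starting material]^2*[reagent]^0.5 (k = 0.110 M⁻¹·⁵ s⁻¹)
    2 reagent → homo dimer (k = 0.00970 M⁻¹ s⁻¹)
    target ⇌ isomer of the product (K = 0.830, k = 0.0230 s⁻¹)
    starting material ⇌ dormant form (K = 0.340, k = 0.0740 s⁻¹)

In gamma the relaxation half-life of target and isomer, 0.228 min, is far shorter than the 50 min of the run, and isomer stands at 45.3% of product. The reagent cost at the end is 1.63 in gamma, with 15% of its reagent still unspent, against 5.04 in alpha. The neighbour of gamma charged with 0.600 equiv of reagent ends at a cost of 1.02 and 26.0% of isomer.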